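**Retrosynthetic overview**

1. Target 18 ← alcohol 17 (oxidation) ← aldehyde 14 + tetradecylmagnesium bromide 16; 14 ← vinyl oxolane 11 by anti-Markovnikov hydration and oxidation, so the two vinyl carbons become the CH2 and C=O of the arm.
2. 11 ← diester 7 by removal of both ester groups from the ring carbon next to the butyl-bearing carbon (target C4).
3. Feature used: the only ring, a cis-2,5-disubstituted oxolane (O1, C2–C5). O1–C5 with its butyl group is the C=O of pentanal; C2–C3–C4 is a three-carbon unit with the latent arm on C2 and a removable malonate on C4. Cutting O1–C2 and C4–C5 gives pentanal 6 and the (S)-vinylcyclopropane-1,1-diester 5; their formal 3+2 annulation is the single ring-forming step and sets both stereocentres.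
4. 5 ← racemic 4 (resolution) ← dimethyl malonate 1 + (E)-1,4-dibromobut-2-ene 2.

Key step: step 3

Remark: 8, 9 and 10 are carried as mixtures of C3 epimers and 17 as a mixture of carbinol epimers, because both centres later become non-stereogenic. Target C2/C5 correspond to C5/C2 in the locants of 7–11.

**Route**

Step 1
Reactants: 1 dimethyl propanedioate (dimethyl malonate); 2 (E)-1,4-dibromobut-2-ene
Product: 4 racemic dimethyl 2-ethenylcyclopropane-1,1-dicarboxylate, via bromobutenyl malonate 3 (not isolated)
Conditions: NaOMe (2.1 equiv), MeOH, 0 °C → reflux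
Reagents that add atoms: none
Why: Malonate double alkylation, in which SN2 displacement of one allylic bromide is followed by intramolecular SN2' (3-exo-trig) closure of the second malonate anion; the (E)-alkene cannot reach the geometry for cyclopentene formation, so the racemic vinylcyclopropane should result.

Step 2
Reactants: 4 racemic dimethyl 2-ethenylcyclopropane-1,1-dicarboxylate
Product: 5 dimethyl (2S)-2-ethenylcyclopropane-1,1-dicarboxylate
Conditions: preparative SFC, amylose tris(3,5-dimethylphenylcarbamate) stationary phase, CO2/i-PrOH, 35 °C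
Reagents that add atoms: none
Why: Resolution of a racemate by chromatography on a chiral stationary phase, which separates the enantiomers through diastereomeric adsorption complexes without any bond change at the stereocentre; the (S) fraction is to be assigned by optical rotation against the known enantiomer.

Step 3
Reactants: 5 dimethyl (2S)-2-ethenylcyclopropane-1,1-dicarboxylate; 6 pentanal
Product: 7 dimethyl (2R,5R)-2-butyl-5-ethenyloxolane-3,3-dicarboxylate
Conditions: Sn(OTf)2 (10 mol %, divalent tin), 6 (3 equiv), CH2Cl2, 0 °C → rt
Reagents that add atoms: none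
Why: Sn(OTf)2 chelates the two ester carbonyls of 5 and polarises the bond between the diester carbon and the vinyl-bearing carbon; the carbonyl oxygen of pentanal then attacks the vinyl-bearing carbon anti to the departing malonate carbon, an SN2-like, strain-releasing opening that inverts this centre and turns (S)-5 into the (R) centre at C5 of 7 (target C2). The tin malonate enolate so formed closes the oxolane by aldol-type C–C bond formation onto the oxocarbenium carbon (5-endo-trig at the electrophile, enol-exo at the nucleophile) through an envelope in which butyl and vinyl are both pseudo-equatorial, which sets C2 of 7 (target C5) cis to the vinyl group. The closest known reaction type is the Lewis-acid-catalysed stereospecific formal 3+2 cycloaddition of 2-aryl- and 2-alkenylcyclopropane-1,1-diesters with aldehydes to cis-2,5-disubstituted oxolanes. The step needs attack at the donor carbon and not at the vinyl terminus (secured by allylic stabilisation at the ring carbon and the favourable five-membered closure), full chirality transfer (secured by the mild divalent tin catalyst and low temperature, which keep the opening associative and avoid a free allyl cation) and cis selectivity (secured by the pseudo-equatorial preference under kinetic control).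

Step 4
Reactants: 7 dimethyl (2R,5R)-2-butyl-5-ethenyloxolane-3,3-dicarboxylate
Product: 8 methyl (2R,5R)-2-butyl-5-ethenyloxolane-3-carboxylate (both C3 epimers)
Conditions: LiCl (3 equiv), H2O (2 equiv), DMSO, 150 °C
Reagents that add atoms: none
Why: Krapcho dealkoxycarbonylation, in which chloride demethylates one ester by SN2 at methyl, the carboxylate loses CO2 and the ester enolate is protonated by water; C2 and C5 are untouched and the new C3 centre is removed later.

Step 5
Reactants: 8 methyl (2R,5R)-2-butyl-5-ethenyloxolane-3-carboxylate
Product: 9 (2R,5R)-2-butyl-5-ethenyloxolane-3-carboxylic acid (both C3 epimers)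
Conditions: LiOH·H2O, THF/MeOH/H2O, rt; then 1 M HCl
Reagents that add atoms: lithium hydroxide, [Li+].[OH-]
Why: Saponification by acyl–oxygen cleavage; epimerisation at C3 is irrelevant, and ring opening by β-elimination of the ring oxygen would be a stereoelectronically disfavoured reverse 5-endo-trig process.

Step 6
Reactants: 9 (2R,5R)-2-butyl-5-ethenyloxolane-3-carboxylic acid
Product: 11 (2R,5R)-2-butyl-5-ethenyloxolane, via Barton ester 10 (not isolated)
Conditions: N-hydroxypyridine-2-thione, DCC, DMAP (cat.), CH2Cl2, 0 °C → rt, dark; then t-BuSH, hν (tungsten lamp), rt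
Reagents that add atoms: none
Why: Barton reductive decarboxylation, in which the O-acyl thiohydroxamate 10 fragments under visible light to CO2 and the C3 radical, and hydrogen-atom transfer from t-BuSH gives the CH2 group; the thiyl radical should be trapped by the thiocarbonyl of 10 faster than it adds to the monosubstituted alkene, and C2 and C5 are not involved.

Step 7
Reactants: 11 (2R,5R)-2-butyl-5-ethenyloxolane
Product: 13 2-[(2R,5R)-5-butyloxolan-2-yl]ethan-1-ol, via B-alkyl-9-BBN adduct 12 (not isolated)
Conditions: 9-BBN, THF, 0 °C → rt; then NaOH, H2O2, H2O, 0 °C → rt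
Reagents that add atoms: hydrogen peroxide, OO
Why: Hydroboration–oxidation, in which the bulky 9-BBN places boron on the terminal vinyl carbon (anti-Markovnikov), so no β-alkoxyborane prone to elimination forms, and alkaline H2O2 replaces boron by hydroxyl with the ring stereocentres untouched.

Step 8
Reactants: 13 2-[(2R,5R)-5-butyloxolan-2-yl]ethan-1-ol
Product: 14 2-[(2R,5R)-5-butyloxolan-2-yl]acetaldehyde
Conditions: TEMPO (10 mol %), PhI(OAc)2, CH2Cl2, rt
Reagents that add atoms: none
Why: TEMPO-catalysed (oxoammonium) oxidation with PhI(OAc)2 as terminal oxidant stops at the aldehyde and needs no base, so the β-alkoxy aldehyde is not exposed to conditions that favour enolisation and β-elimination of the ring oxygen.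

Step 9
Reactants: 14 2-[(2R,5R)-5-butyloxolan-2-yl]acetaldehyde; 15 1-bromotetradecane
Product: 17 1-[(2R,5R)-5-butyloxolan-2-yl]hexadecan-2-ol (both carbinol epimers), via tetradecylmagnesium bromide 16 (not isolated)
Conditions: 15, Mg, THF, rt → 50 °C; then 14, THF, −78 → −20 °C; aq NH4Cl
Reagents that add atoms: none
Why: Grignard addition of a primary alkylmagnesium bromide to an unhindered aldehyde at low temperature, where 1,2-addition should outrun enolisation; the carbinol centre is formed without control because it is oxidised in the next step.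

Step 10
Reactants: 17 1-[(2R,5R)-5-butyloxolan-2-yl]hexadecan-2-ol
Product: 18 1-[(2R,5R)-5-butyloxolan-2-yl]hexadecan-2-one
Conditions: Dess–Martin periodinane, pyridine, CH2Cl2, 0 °C → rt
Reagents that add atoms: none
Why: Dess–Martin oxidation of the secondary alcohol under pyridine-buffered, near-neutral conditions gives the β-alkoxy ketone without acid- or base-mediated retro-oxa-Michael opening that could epimerise C2 of the oxolane.

**Compound list**

1 | dimethyl propanedioate (dimethyl malonate) | COC(=O)CC(=O)OC | starting material
2 | (E)-1,4-dibromobut-2-ene | BrC/C=C/CBr | starting material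
3 | dimethyl 2-[(2E)-4-bromobut-2-en-1-yl]propanedioate | COC(=O)C(C/C=C/CBr)C(=O)OC | intermediate (not isolated)
4 | racemic dimethyl 2-ethenylcyclopropane-1,1-dicarboxylate | C=CC1CC1(C(=O)OC)C(=O)OC | intermediate
5 | dimethyl (2S)-2-ethenylcyclopropane-1,1-dicarboxylate | C=C[C@@H]1CC1(C(=O)OC)C(=O)OC | intermediate
6 | pentanal | CCCCC=O | starting material
7 | dimethyl (2R,5R)-2-butyl-5-ethenyloxolane-3,3-dicarboxylate (butyl and vinyl cis) | C=C[C@H]1CC(C(=O)OC)(C(=O)OC)[C@@H](CCCC)O1 | intermediate
8 | methyl (2R,5R)-2-butyl-5-ethenyloxolane-3-carboxylate, both C3 epimers | C=C[C@H]1CC(C(=O)OC)[C@@H](CCCC)O1 | intermediate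
9 | (2R,5R)-2-butyl-5-ethenyloxolane-3-carboxylic acid, both C3 epimers | C=C[C@H]1CC(C(=O)O)[C@@H](CCCC)O1 | intermediate
10 | 2-sulfanylidenepyridin-1(2H)-yl (2R,5R)-2-butyl-5-ethenyloxolane-3-carboxylate (Barton ester), both C3 epimers | C=C[C@H]1CC(C(=O)ON2C=CC=CC2=S)[C@@H](CCCC)O1 | intermediate (not isolated)
11 | (2R,5R)-2-butyl-5-ethenyloxolane (cis) | C=C[C@H]1CC[C@@H](CCCC)O1 | intermediate
12 | 9-{2-[(2S,5R)-5-butyloxolan-2-yl]ethyl}-9-borabicyclo[3.3.1]nonane (same cis geometry; the C2 descriptor changes only because boron lowers the CIP rank of the arm) | C1CC2CCCC(C1)B2CC[C@H]1CC[C@@H](CCCC)O1 | intermediate (not isolated)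
13 | 2-[(2R,5R)-5-butyloxolan-2-yl]ethan-1-ol | OCC[C@H]1CC[C@@H](CCCC)O1 | intermediate
14 | 2-[(2R,5R)-5-butyloxolan-2-yl]acetaldehyde | O=CC[C@H]1CC[C@@H](CCCC)O1 | intermediate
15 | 1-bromotetradecane | CCCCCCCCCCCCCCBr | starting material
16 | tetradecylmagnesium bromide | CCCCCCCCCCCCCC[Mg]Br | intermediate (not isolated)
17 | 1-[(2R,5R)-5-butyloxolan-2-yl]hexadecan-2-ol, both carbinol epimers | CCCCCCCCCCCCCCC(O)C[C@H]1CC[C@@H](CCCC)O1 | intermediate
18 | 1-[(2R,5R)-5-butyloxolan-2-yl]hexadecan-2-one | CCCCCCCCCCCCCCC(=O)C[C@H]1CC[C@@H](CCCC)O1 | target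

**Step count**

Total: 10 steps. Longest linear sequence: 10 steps (1 and 2 to 18; the Grignard reagent is made within step 9).

**Steps most likely to fail and fallbacks**

Step 3. The tin-activated vinylcyclopropane may ionise reversibly to an allyl cation–malonate ion pair and re-close before the aldehyde adds, which would erode the enantiopurity; the enolisable aldehyde may also self-condense or trimerise under the Lewis acid. The fallback moves the resolution behind the annulation, so chirality transfer no longer matters. It sets out from racemic 4: annulation with 6 under SnCl4 (tetravalent tin, 5–10 mol %, CH2Cl2, −78 °C → rt) should give racemic dimethyl cis-2-butyl-5-ethenyloxolane-3,3-dicarboxylate F1. Preparative SFC of F1 on a chiral stationary phase should then deliver the (2R,5R) enantiomer, which is 7. The route is rejoined at 7, and step 2 is not needed.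

Step 6. The thiol may add to the vinyl group in a radical thiol-ene process, the chain may be diverted through the allylic ether position, and the volatile product may be lost on concentration. The fallback removes the alkene before the radical step and sets out from 8. Hydroboration with 9-BBN (THF, rt) and oxidation with NaBO3·4H2O, which spares the methyl ester, should give methyl (2R,5R)-2-butyl-5-(2-hydroxyethyl)oxolane-3-carboxylate F2. Silylation (t-BuMe2SiCl, imidazole, DMF) should give methyl (2R,5R)-2-butyl-5-{2-[tert-butyl(dimethyl)silyl]oxyethyl}oxolane-3-carboxylate F3. Saponification (LiOH, THF/MeOH/H2O; citric acid work-up) should give (2R,5R)-2-butyl-5-{2-[tert-butyl(dimethyl)silyl]oxyethyl}oxolane-3-carboxylic acid F4. Barton decarboxylation as in step 6 would pass through the ester 2-sulfanylidenepyridin-1(2H)-yl (2R,5R)-2-butyl-5-{2-[tert-butyl(dimethyl)silyl]oxyethyl}oxolane-3-carboxylate F5 and should give the non-volatile tert-butyl{2-[(2R,5R)-5-butyloxolan-2-yl]ethoxy}dimethylsilane F6. Desilylation with Bu4NF (THF, rt) gives 13, where the route is rejoined; steps 5–7 are replaced.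

Step 9. The basic Grignard reagent may enolise the β-alkoxy aldehyde, after which β-elimination of the ring oxygen would open the ring and lose the C2 configuration; reduction of the aldehyde by β-hydride transfer is also possible. The fallback changes the electrophile so that no enolisable aldehyde and no final oxidation are needed, and sets out from 13. Oxidation with TEMPO (cat.) and PhI(OAc)2 in MeCN/H2O should give 2-[(2R,5R)-5-butyloxolan-2-yl]acetic acid F7. Coupling with MeNH(OMe)·HCl (EDC·HCl, N-methylmorpholine, CH2Cl2) should give the Weinreb amide 2-[(2R,5R)-5-butyloxolan-2-yl]-N-methoxy-N-methylacetamide F8. Addition of 16 (THF, 0 °C) should give the ketone on work-up through the stable magnesium chelate. The route is rejoined at the target 18; steps 8–10 are replaced.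

**Further compounds**

F1 | step 3 | racemic dimethyl cis-2-butyl-5-ethenyloxolane-3,3-dicarboxylate (1:1 mixture of the (2R,5R) and (2S,5S) enantiomers) | C=C[C@H]1CC(C(=O)OC)(C(=O)OC)[C@@H](CCCC)O1.C=C[C@@H]1CC(C(=O)OC)(C(=O)OC)[C@H](CCCC)O1
F2 | step 6 | methyl (2R,5R)-2-butyl-5-(2-hydroxyethyl)oxolane-3-carboxylate, both C3 epimers | OCC[C@H]1CC(C(=O)OC)[C@@H](CCCC)O1
F3 | step 6 | methyl (2R,5R)-2-butyl-5-{2-[tert-butyl(dimethyl)silyl]oxyethyl}oxolane-3-carboxylate, both C3 epimers | CC(C)(C)[Si](C)(C)OCC[C@H]1CC(C(=O)OC)[C@@H](CCCC)O1
F4 | step 6 | (2R,5R)-2-butyl-5-{2-[tert-butyl(dimethyl)silyl]oxyethyl}oxolane-3-carboxylic acid, both C3 epimers | CC(C)(C)[Si](C)(C)OCC[C@H]1CC(C(=O)O)[C@@H](CCCC)O1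
F5 | step 6 | 2-sulfanylidenepyridin-1(2H)-yl (2R,5R)-2-butyl-5-{2-[tert-butyl(dimethyl)silyl]oxyethyl}oxolane-3-carboxylate, both C3 epimers | CC(C)(C)[Si](C)(C)OCC[C@H]1CC(C(=O)ON2C=CC=CC2=S)[C@@H](CCCC)O1
F6 | step 6 | tert-butyl{2-[(2R,5R)-5-butyloxolan-2-yl]ethoxy}dimethylsilane | CC(C)(C)[Si](C)(C)OCC[C@H]1CC[C@@H](CCCC)O1
F7 | step 9 | 2-[(2R,5R)-5-butyloxolan-2-yl]acetic acid | OC(=O)C[C@H]1CC[C@@H](CCCC)O1
F8 | step 9 | 2-[(2R,5R)-5-butyloxolan-2-yl]-N-methoxy-N-methylacetamide | CON(C)C(=O)C[C@H]1CC[C@@H](CCCC)O1
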